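**Plan**

1. Elemane numbering is used: ring C5–C10; C1=C2 vinyl and C14 methyl on C10; C3=C4–C15 on C5; lactone C12(=O)–O–C6 with C11 on C7; ester oxygen on C8. With the C10 methyl β, the target is 5α-H, 6β-H, 7α-H, 8α-O, so all ring substituents are equatorial and the C10 methyl is axial.
2. Retrosynthesis: (i) cut the C8 ester (side-chain acid 23) and the exocyclic methylenes C13 and C3; (ii) cut together the lactone O–C6 bond and the ring bond C7–C8, which opens both rings to the acyclic aldehyde diacid 10; (iii) cut C5–C10 by an Ireland–Claisen transform to trans-3-hexenedioic acid and an E-allylic alcohol.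
3. The feature that allows (ii): the lactone oxygen on C6 and the oxygen on C8 are 1,3 on the cyclohexane, with the CH2CO2H-bearing C7 between them. This is the retron of a Prins addition of a C8 aldehyde to an E-C6=C7 alkene, terminated at C6 by the C12 carboxyl of a β,γ-unsaturated acid.
4. Forward: chain assembly, then C5–C10 by rearrangement, then the cyclohexane ring (C5–C10) and the γ-lactone ring (O–C6–C7–C11–C12) closed in one step, then C4 and C11 elaborated, then the side chain attached.
5. Stereochemistry: C5 and C10 come from the chair Ireland–Claisen rearrangement (E-alkene, Z-(O) enolate, chiral boron reagent for the absolute sense). C6, C7 and C8 come from the chair of the bicyclisation. The side-chain centre comes from (R)-solketal.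

Key step: step 7

Assumption: the (R,R)-diazaborolidine is taken to deliver the (2R,3′S) acid 7, by analogy with E-allylic esters of this reagent class; if the sense were opposite, its (S,S)-antipode would be used.

**Route**

Step 1
Reactants: 1 4-(tert-butyldimethylsilyloxy)but-1-yne
Product: 3 (2E)-5-(tert-butyldimethylsilyloxy)-3-methylpent-2-en-1-ol, via alkenylalane 2 (not isolated)
Conditions: AlMe3, Cp2ZrCl2 (20 mol %), CH2Cl2, 0 °C → rt; then (CH2O)n, THF, rt; aqueous work-up
Reagents that add atoms: trimethylaluminium C[Al](C)C; formaldehyde (as paraformaldehyde) C=O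
Why: Zirconium-catalysed syn carboalumination (Negishi) should place CH3 on the internal and Al on the terminal alkyne carbon, and hydroxymethylation of the alkenylalane with retention fixes the E-trisubstituted alkene needed for the later chair rearrangement.

Step 2
Reactants: 3 (2E)-5-(tert-butyldimethylsilyloxy)-3-methylpent-2-en-1-ol (2 equiv); 4 (3E)-hex-3-enedioic acid
Product: 5 bis[(2E)-5-(tert-butyldimethylsilyloxy)-3-methylpent-2-en-1-yl] (3E)-hex-3-enedioate
Conditions: DCC, DMAP (cat.), CH2Cl2, 0 °C
Reagents that add atoms: none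
Why: Carbodiimide (Steglich) esterification of both carboxyl groups at low temperature should keep the β,γ-alkene in place, and the symmetric diester makes the two α-CH2 groups equivalent for step 3.

Step 3
Reactants: 5 bis-allylic diester
Product: 7 (2R,3E)-2-[(3S)-5-(tert-butyldimethylsilyloxy)-3-methylpent-1-en-3-yl]hex-3-enedioic acid 6-[(2E)-5-(tert-butyldimethylsilyloxy)-3-methylpent-2-en-1-yl] ester, via boron ketene acetal 6 (not isolated)
Conditions: (R,R)-2-bromo-4,5-diphenyl-1,3-bis{[3,5-bis(trifluoromethyl)phenyl]sulfonyl}-1,3,2-diazaborolidine (1.1 equiv), i-Pr2NEt, CH2Cl2, −78 °C; then −20 °C; aqueous work-up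
Reagents that add atoms: none
Why: Enantioselective Ireland–Claisen rearrangement through a chiral boron ketene acetal: the Z-(O) enolate and the E-allyl unit should pass through a chair that joins C5 to C10 with the carboxyl and the new vinyl group in the relationship that is trans-diequatorial on the later ring, while the C2-symmetric diazaborolidine shields one enolate face and sets the absolute configuration of both centres.

Step 4
Reactants: 7 half-ester acid
Product: 8 (2R,3E)-2-[(3S)-5-(tert-butyldimethylsilyloxy)-3-methylpent-1-en-3-yl]hex-3-enedioic acid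
Conditions: LiOH, THF/H2O, 0 °C → rt; then aqueous HCl to pH 3
Reagents that add atoms: lithium hydroxide [Li+].[OH-]
Why: Saponification should cleave the unhindered allylic ester, give the diacid and return alcohol 3 for re-use.

Step 5
Reactants: 8 silyl ether diacid
Product: 9 (2R,3E)-2-[(3S)-5-hydroxy-3-methylpent-1-en-3-yl]hex-3-enedioic acid
Conditions: HF·pyridine, pyridine, THF, 0 °C
Reagents that add atoms: none
Why: Buffered fluoride cleavage of the primary silyl ether; 9 is oxidised at once so that the δ-hydroxy acid does not close to a δ-lactone.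

Step 6
Reactants: 9 hydroxy diacid
Product: 10 (2R,3E)-2-[(3S)-3-methyl-5-oxopent-1-en-3-yl]hex-3-enedioic acid
Conditions: Dess–Martin periodinane, CH2Cl2, 0 °C → rt
Reagents that add atoms: none
Why: Dess–Martin oxidation of the primary alcohol to the aldehyde tolerates the free acids and the alkenes, and the non-basic medium cannot epimerise C5 or move the β,γ-alkene.

Step 7
Reactants: 10 aldehyde diacid
Product: 11 6-ethenyl-4-hydroxy-6-methyl-2-oxooctahydro-1-benzofuran-7-carboxylic acid (trans-fused; 5α-H, 6β-H, 7α-H, 8α-OH, 10β-CH3)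
Conditions: Sc(OTf)3 (10 mol %), CH2Cl2, 0 °C → rt
Reagents that add atoms: none
Why: Proposed new method: Sc(OTf)3 activates the C8 aldehyde, C7 of the E-C6=C7 alkene attacks it and, as positive charge builds at C6, the C12 carboxyl oxygen adds anti and loses its proton, so that the acyclic aldehyde diacid isomerises to the bicyclic hydroxy lactone; the closest known reaction types are the Lewis-acid Prins cyclisation of 5-hexenals to 3-halocyclohexanols and cation–olefin cyclisations terminated by a carboxylic acid. The cyclohexane closes 6-exo-trig at the carbonyl carbon with both alkene carbons in the ring (chair), and the γ-lactone closes by 5-endo attack of oxygen at C6, which is feasible because C6 is carbocation-like when that bond forms. C8 is set by the equatorial position of the scandium-bound carbonyl oxygen (an axial oxygen would meet the axial C10 methyl), C7 by the E geometry of the alkene, which puts the CH2CO2H arm equatorial, and C6 by anti addition, which brings the lactone oxygen in equatorially and makes the ring fusion trans. The existing centres choose the chair that has only the C10 methyl axial (vinyl and C5–CO2H equatorial), and this fixes the three new centres relative to C5 and C10. The step needs bond formation at C7 and not at C6, and capture by the C12 carboxyl alone: closure through C6 would leave a cation at C7 that the C12 acid could trap only as a β-lactone, the C4 acid can reach C6 only as a β-lactone, the vinyl group could add only in a 5-endo mode, and the triflate counter-ion is not nucleophilic.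

Step 8
Reactants: 11 hydroxy lactone acid
Product: 12 triethylsilyl 6-ethenyl-6-methyl-2-oxo-4-(triethylsilyloxy)octahydro-1-benzofuran-7-carboxylate
Conditions: Et3SiCl (2.5 equiv), imidazole, CH2Cl2, 0 °C; non-aqueous work-up
Reagents that add atoms: chlorotriethylsilane CC[Si](Cl)(CC)CC
Why: Silylation of the C8 hydroxyl and of the carboxyl protects O8 at once against translactonisation and against the later basic steps, and the silyl ester is the form from which the acid chloride can be made under neutral conditions.

Step 9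
Reactants: 12 bis-silyl compound
Product: 14 6-ethenyl-7-[(methoxymethoxy)acetyl]-6-methyl-4-(triethylsilyloxy)hexahydro-1-benzofuran-2(3H)-one, via acid chloride 13 (not isolated)
Conditions: (COCl)2, DMF (cat.), CH2Cl2, 0 °C; then Bu3SnCH2OCH2OCH3, PdCl2(PPh3)2 (5 mol %), toluene, 80 °C
Reagents that add atoms: tributyl[(methoxymethoxy)methyl]stannane CCCC[Sn](CCCC)(CCCC)COCOC
Why: The silyl ester should be converted to the acid chloride without free HCl, and palladium-catalysed acyl Stille (Kosugi–Migita–Stille) coupling with the α-alkoxymethylstannane should give the ketone carrying C15 without touching the lactone; C5 stays equatorial, its favoured configuration.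

Step 10
Reactants: 14 α-alkoxy ketone
Product: 15 6-ethenyl-7-[3-(methoxymethoxy)prop-1-en-2-yl]-6-methyl-4-(triethylsilyloxy)hexahydro-1-benzofuran-2(3H)-one
Conditions: Zn, CH2Br2, TiCl4, THF/CH2Cl2, 0 °C → rt
Reagents that add atoms: dibromomethane BrCBr
Why: Takai–Lombardo methylenation is non-basic, so the β-acyloxy ketone should not eliminate and the lactone carbonyl should be left alone.

Step 11
Reactants: 15 lactone
Product: 18 6-ethenyl-7-[3-(methoxymethoxy)prop-1-en-2-yl]-6-methyl-3-methylidene-4-(triethylsilyloxy)hexahydro-1-benzofuran-2(3H)-one, via Mannich base 16 (not isolated), via ammonium iodide 17 (not isolated)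
Conditions: LiN(i-Pr)2, THF, −78 °C; CH2=NMe2+ I−, −78 °C → rt; then CH3I, MeOH, rt; then aqueous NaHCO3, rt
Reagents that add atoms: N,N-dimethylmethyleneiminium iodide C=[N+](C)C.[I-]
Why: α-Methylenation by Mannich reaction of the lactone lithium enolate with Eschenmoser's salt, N-methylation and Hofmann-type elimination; C11 is the only enolisable position and the elimination can only give the exocyclic alkene, so C7 is untouched.

Step 12
Reactants: 18 silyl ether
Product: 19 6-ethenyl-4-hydroxy-7-[3-(methoxymethoxy)prop-1-en-2-yl]-6-methyl-3-methylidenehexahydro-1-benzofuran-2(3H)-one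
Conditions: HF·pyridine, pyridine, THF, 0 °C
Reagents that add atoms: none
Why: Fluoride cleavage of the secondary triethylsilyl ether under buffered acidic conditions should leave the MOM ether and the α-methylene lactone intact.

Step 13
Reactants: 20 (R)-(2,2-dimethyl-1,3-dioxolan-4-yl)methanol [(R)-solketal]
Product: 21 (S)-2,2-dimethyl-1,3-dioxolane-4-carbaldehyde
Conditions: (COCl)2, DMSO, CH2Cl2, −78 °C; then Et3N, −78 °C → 0 °C
Reagents that add atoms: none
Why: Swern oxidation; the α-alkoxy aldehyde is kept cold and used crude so that its stereocentre is not racemised.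

Step 14
Reactants: 21 (S)-aldehyde
Product: 22 (R)-4-ethynyl-2,2-dimethyl-1,3-dioxolane
Conditions: dimethyl (1-diazo-2-oxopropyl)phosphonate, K2CO3, MeOH, 0 °C → rt
Reagents that add atoms: dimethyl (1-diazo-2-oxopropyl)phosphonate COP(=O)(OC)C(=[N+]=[N-])C(C)=O
Why: Ohira–Bestmann homologation converts the aldehyde to the terminal alkyne under mild carbonate conditions that should preserve the adjacent stereocentre.

Step 15
Reactants: 22 (R)-alkyne
Product: 23 2-[(4R)-2,2-dimethyl-1,3-dioxolan-4-yl]prop-2-enoic acid
Conditions: Pd(OAc)2 (2 mol %), 2-(diphenylphosphino)pyridine, CH3SO3H (cat.), CO (20 bar), H2O, acetone, 45 °C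
Reagents that add atoms: carbon monoxide [C-]#[O+]; water O
Why: Palladium-catalysed Markovnikov hydrocarboxylation of the terminal alkyne with a P,N-ligand (Reppe-type carbonylation) should place the carboxyl on the internal carbon and give the 2-substituted acrylic acid, with acetone as co-solvent keeping the acetonide.

Step 16
Reactants: 19 C8 alcohol; 23 acrylic acid
Product: 24 C8 ester of 19 with 23 (15-O-MOM ether and side-chain acetonide of the target)
Conditions: N,N′-diisopropylcarbodiimide, DMAP, CH2Cl2, 0 °C → rt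
Reagents that add atoms: none
Why: Steglich esterification of the equatorial C8 hydroxyl; the stereocentre of 23 is β to the carboxyl and cannot epimerise through a ketene or enolate.

Step 17
Reactants: 24 protected ester
Product: 25 target, 8α-[(3R)-3,4-dihydroxy-2-methylidenebutanoyloxy]-15-hydroxyelema-1,3,11(13)-trien-12,6α-olide
Conditions: Me2BBr, CH2Cl2, −78 °C; then aqueous NaHCO3
Reagents that add atoms: none
Why: Acetal cleavage with dimethylboron bromide should remove the MOM ether and the acetonide at low temperature without attacking the esters, the α-methylene lactone or the allylic alcohols.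

**Compound list**

1 | 4-(tert-butyldimethylsilyloxy)but-1-yne | C#CCCO[Si](C)(C)C(C)(C)C | starting material
2 | (E)-[4-(tert-butyldimethylsilyloxy)-2-methylbut-1-en-1-yl]dimethylalane | C/C(=C\[Al](C)C)CCO[Si](C)(C)C(C)(C)C | intermediate (not isolated)
3 | (2E)-5-(tert-butyldimethylsilyloxy)-3-methylpent-2-en-1-ol | C/C(=C\CO)CCO[Si](C)(C)C(C)(C)C | intermediate
4 | (3E)-hex-3-enedioic acid | OC(=O)C/C=C/CC(=O)O | starting material
5 | bis[(2E)-5-(tert-butyldimethylsilyloxy)-3-methylpent-2-en-1-yl] (3E)-hex-3-enedioate | C/C(=C\COC(=O)C/C=C/CC(=O)OC/C=C(\C)CCO[Si](C)(C)C(C)(C)C)CCO[Si](C)(C)C(C)(C)C | intermediate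
6 | Z-(O) boron ketene acetal of 5, oxygen-bound to the (R,R)-diazaborolidine | C/C(=C\CO/C(=C/C=C/CC(=O)OC/C=C(\C)CCO[Si](C)(C)C(C)(C)C)OB1N(S(=O)(=O)c2cc(cc(c2)C(F)(F)F)C(F)(F)F)[C@H](c2ccccc2)[C@@H](c2ccccc2)N1S(=O)(=O)c2cc(cc(c2)C(F)(F)F)C(F)(F)F)CCO[Si](C)(C)C(C)(C)C | intermediate (not isolated)
7 | (2R,3E)-2-[(3S)-5-(tert-butyldimethylsilyloxy)-3-methylpent-1-en-3-yl]hex-3-enedioic acid 6-[(2E)-5-(tert-butyldimethylsilyloxy)-3-methylpent-2-en-1-yl] ester | C=C[C@](C)(CCO[Si](C)(C)C(C)(C)C)[C@H](C(=O)O)/C=C/CC(=O)OC/C=C(\C)CCO[Si](C)(C)C(C)(C)C | intermediate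
8 | (2R,3E)-2-[(3S)-5-(tert-butyldimethylsilyloxy)-3-methylpent-1-en-3-yl]hex-3-enedioic acid | C=C[C@](C)(CCO[Si](C)(C)C(C)(C)C)[C@H](C(=O)O)/C=C/CC(=O)O | intermediate
9 | (2R,3E)-2-[(3S)-5-hydroxy-3-methylpent-1-en-3-yl]hex-3-enedioic acid | C=C[C@](C)(CCO)[C@H](C(=O)O)/C=C/CC(=O)O | intermediate
10 | (2R,3E)-2-[(3S)-3-methyl-5-oxopent-1-en-3-yl]hex-3-enedioic acid | C=C[C@](C)(CC=O)[C@H](C(=O)O)/C=C/CC(=O)O | intermediate
11 | 6-ethenyl-4-hydroxy-6-methyl-2-oxooctahydro-1-benzofuran-7-carboxylic acid (trans-fused, all substituents equatorial, C6 methyl axial) | C=C[C@]1(C)C[C@H](O)[C@H]2CC(=O)O[C@@H]2[C@H]1C(=O)O | intermediate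
12 | triethylsilyl 6-ethenyl-6-methyl-2-oxo-4-(triethylsilyloxy)octahydro-1-benzofuran-7-carboxylate | C=C[C@]1(C)C[C@H](O[Si](CC)(CC)CC)[C@H]2CC(=O)O[C@@H]2[C@H]1C(=O)O[Si](CC)(CC)CC | intermediate
13 | 6-ethenyl-6-methyl-2-oxo-4-(triethylsilyloxy)octahydro-1-benzofuran-7-carbonyl chloride | C=C[C@]1(C)C[C@H](O[Si](CC)(CC)CC)[C@H]2CC(=O)O[C@@H]2[C@H]1C(Cl)=O | intermediate (not isolated)
14 | 6-ethenyl-7-[(methoxymethoxy)acetyl]-6-methyl-4-(triethylsilyloxy)hexahydro-1-benzofuran-2(3H)-one | C=C[C@]1(C)C[C@H](O[Si](CC)(CC)CC)[C@H]2CC(=O)O[C@@H]2[C@H]1C(=O)COCOC | intermediate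
15 | 6-ethenyl-7-[3-(methoxymethoxy)prop-1-en-2-yl]-6-methyl-4-(triethylsilyloxy)hexahydro-1-benzofuran-2(3H)-one | C=C[C@]1(C)C[C@H](O[Si](CC)(CC)CC)[C@H]2CC(=O)O[C@@H]2[C@H]1C(=C)COCOC | intermediate
16 | 3-[(dimethylamino)methyl] derivative of 15 (mixture of C3 epimers) | C=C[C@]1(C)C[C@H](O[Si](CC)(CC)CC)[C@H]2C(CN(C)C)C(=O)O[C@@H]2[C@H]1C(=C)COCOC | intermediate (not isolated)
17 | 3-[(trimethylammonio)methyl] derivative of 15, iodide (mixture of C3 epimers) | C=C[C@]1(C)C[C@H](O[Si](CC)(CC)CC)[C@H]2C(C[N+](C)(C)C)C(=O)O[C@@H]2[C@H]1C(=C)COCOC.[I-] | intermediate (not isolated)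
18 | 6-ethenyl-7-[3-(methoxymethoxy)prop-1-en-2-yl]-6-methyl-3-methylidene-4-(triethylsilyloxy)hexahydro-1-benzofuran-2(3H)-one | C=C[C@]1(C)C[C@H](O[Si](CC)(CC)CC)[C@H]2C(=C)C(=O)O[C@@H]2[C@H]1C(=C)COCOC | intermediate
19 | 6-ethenyl-4-hydroxy-7-[3-(methoxymethoxy)prop-1-en-2-yl]-6-methyl-3-methylidenehexahydro-1-benzofuran-2(3H)-one | C=C[C@]1(C)C[C@H](O)[C@H]2C(=C)C(=O)O[C@@H]2[C@H]1C(=C)COCOC | intermediate
20 | (R)-(2,2-dimethyl-1,3-dioxolan-4-yl)methanol | OC[C@@H](O1)COC1(C)C | starting material
21 | (S)-2,2-dimethyl-1,3-dioxolane-4-carbaldehyde | O=C[C@@H](O1)COC1(C)C | intermediate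
22 | (R)-4-ethynyl-2,2-dimethyl-1,3-dioxolane | C#C[C@@H](O1)COC1(C)C | intermediate
23 | 2-[(4R)-2,2-dimethyl-1,3-dioxolan-4-yl]prop-2-enoic acid | OC(=O)C(=C)[C@@H](O1)COC1(C)C | intermediate
24 | 8α-{2-[(4R)-2,2-dimethyl-1,3-dioxolan-4-yl]prop-2-enoyloxy}-15-(methoxymethoxy)elema-1,3,11(13)-trien-12,6α-olide | C=C[C@]1(C)C[C@H](OC(=O)C(=C)[C@@H](O3)COC3(C)C)[C@H]2C(=C)C(=O)O[C@@H]2[C@H]1C(=C)COCOC | intermediate
25 | 8α-[(3R)-3,4-dihydroxy-2-methylidenebutanoyloxy]-15-hydroxyelema-1,3,11(13)-trien-12,6α-olide | C=C[C@]1(C)C[C@H](OC(=O)C(=C)[C@@H](O)CO)[C@H]2C(=C)C(=O)O[C@@H]2[C@H]1C(=C)CO | target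

**Step count and risks**

Total steps: 17. Longest linear sequence: 14 (steps 1–12, 16, 17).

Steps most likely to fail:

Step 7 (Proposed new method). The process may be diverted by closure in the 5-ring ene mode with proton loss from C11, by capture of the activated aldehyde by the C4 carboxyl as a cyclic acylal, or by low reactivity of the 1,2-disubstituted alkene.

Step 3. Control of enolate geometry or of the enolate face may be incomplete, giving diastereomer and enantiomer mixtures, and the second ester may rearrange as well. The fallback sets out from 5 and returns at 7. Classical Ireland–Claisen rearrangement through the silyl ketene acetal (LiN(i-Pr)2, Me3SiCl, THF/HMPA, −78 °C → rt; the polar co-solvent favours the Z-(O) enolate) should give 7 as the racemate, that is together with its mirror image ent-7 F1. Crystallisation of the salt of 7 with 1-phenylethylamine F2 (amine enantiomer as required for this salt to separate), followed by acidification, returns enantiopure 7.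

Step 9. The hindered acyl–palladium intermediate may lose CO, and transfer of the alkoxymethyl group from tin may be slow. The fallback sets out from 12, passes through 13 and returns at 14. Acid chloride 13 with CH2N2 (Et2O, 0 °C) should give the diazoketone 7-(diazoacetyl)-6-ethenyl-6-methyl-4-(triethylsilyloxy)hexahydro-1-benzofuran-2(3H)-one F3. Rh2(OAc)4-catalysed O–H insertion into water (THF/H2O, rt) should give the hydroxymethyl ketone 6-ethenyl-7-(hydroxyacetyl)-6-methyl-4-(triethylsilyloxy)hexahydro-1-benzofuran-2(3H)-one F4. CH3OCH2Cl with i-Pr2NEt (CH2Cl2, 0 °C) then gives 14.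

**Further compounds**

F1 | step 3 | ent-7, (2S,3E)-2-[(3R)-5-(tert-butyldimethylsilyloxy)-3-methylpent-1-en-3-yl]hex-3-enedioic acid 6-[(2E)-5-(tert-butyldimethylsilyloxy)-3-methylpent-2-en-1-yl] ester | C=C[C@@](C)(CCO[Si](C)(C)C(C)(C)C)[C@@H](C(=O)O)/C=C/CC(=O)OC/C=C(\C)CCO[Si](C)(C)C(C)(C)C
F2 | step 3 | 1-phenylethylammonium salt of 7 (amine drawn without its configuration) | C=C[C@](C)(CCO[Si](C)(C)C(C)(C)C)[C@H](C(=O)[O-])/C=C/CC(=O)OC/C=C(\C)CCO[Si](C)(C)C(C)(C)C.CC([NH3+])c1ccccc1
F3 | step 9 | 7-(diazoacetyl)-6-ethenyl-6-methyl-4-(triethylsilyloxy)hexahydro-1-benzofuran-2(3H)-one | C=C[C@]1(C)C[C@H](O[Si](CC)(CC)CC)[C@H]2CC(=O)O[C@@H]2[C@H]1C(=O)C=[N+]=[N-]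
F4 | step 9 | 6-ethenyl-7-(hydroxyacetyl)-6-methyl-4-(triethylsilyloxy)hexahydro-1-benzofuran-2(3H)-one | C=C[C@]1(C)C[C@H](O[Si](CC)(CC)CC)[C@H]2CC(=O)O[C@@H]2[C@H]1C(=O)CO
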